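**Plan**

- Retrosynthesis: the five MOM ethers come off first. Then the O1–C2 bond of ring C is cut (oxa-Michael), the enone C=C bond (Claisen–Schmidt, detaching ring B), the aryl–acetyl bond at C4a (Stille, back to an aryl iodide) and the two C–CH3 bonds of the carbinol (Grignard, back to a lactone). Last come the benzylic CH2–CH bond and the aryl O–C(=O) bond of that lactone.
- Enabling feature: a ring-A oxygen ortho to C8, then C8, the benzylic CH2, the stereogenic CH and the carbinol carbon are the six ring atoms of a 3-prenyl-3,4-dihydrocoumarin. Here that oxygen is the one on C8a that ends as O1; the C7 oxygen is its twin across C8. The hydrated lavandulyl arm is thus a lactone opened by two methyl nucleophiles.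
- Forward: ring A is taken from 2,4,6-trihydroxybenzaldehyde to an iodinated silyloxybenzyl acetate. The lactone ring is annulated onto it and opened to phenol and tertiary alcohol. The iodide, a spectator until then, is exchanged for acetyl, ring B is joined by aldol condensation, ring C is closed and the phenols are freed.
- Stereochemistry: the side-chain centre (R) comes from the chiral triazolium carbene in the annulation; C2 (S) comes from a cinchona thiourea catalyst in the ring-C closure.

Key step: step 7

Assumption: the antipode of the triazolium catalyst (step 7) that gives 3R is chosen by analogy with the closest model reactions; both series are accessible, so the choice can be corrected after a first run. The cinchona thiourea (step 12), also accessible in both series, is used as the pseudoenantiomer that a first run shows to deliver 2S.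
Assumption: 5-methylhex-4-enoic acid is taken as purchasable.

**Step 1**
Reactants: 1 2,4,6-trihydroxybenzaldehyde
Product: 2 2-hydroxy-4,6-bis(methoxymethoxy)benzaldehyde
Conditions: MOMCl (2.2 equiv), iPr2NEt, CH2Cl2, 0 °C → rt
Reagents that add atoms: chloromethyl methyl ether, COCCl
Why: Base-mediated O-alkylation (Williamson-type MOM ether formation) takes the para hydroxyl and one ortho hydroxyl, while the last ortho hydroxyl is held in a hydrogen bond to the formyl group and stays free under amine-base conditions.

**Step 2**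
Reactants: 2 2-hydroxy-4,6-bis(methoxymethoxy)benzaldehyde
Product: 3 2-hydroxy-3-iodo-4,6-bis(methoxymethoxy)benzaldehyde
Conditions: NIS (1.05 equiv), DMF, 0 °C → rt, dark
Reagents that add atoms: N-iodosuccinimide, O=C1CCC(=O)N1I
Why: Electrophilic aromatic iodination of 2-hydroxy-4,6-dialkoxyaryl carbonyl compounds goes ortho to the free phenol, which places iodine on the carbon that becomes C4a next to the oxygen that becomes O1, and the acid-free medium spares the MOM ethers.

**Step 3**
Reactants: 3 2-hydroxy-3-iodo-4,6-bis(methoxymethoxy)benzaldehyde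
Product: 4 2-(tert-butyldimethylsilyloxy)-3-iodo-4,6-bis(methoxymethoxy)benzaldehyde
Conditions: TBSCl, imidazole, DMAP (cat.), DMF, rt → 40 °C
Reagents that add atoms: tert-butyldimethylsilyl chloride, CC(C)(C)[Si](C)(C)Cl
Why: Imidazole/DMAP-mediated silyl ether formation on the hindered phenol installs the single fluoride-labile group that later triggers methide formation, with aldehyde, iodide and MOM ethers inert.

**Step 4**
Reactants: 4 2-(tert-butyldimethylsilyloxy)-3-iodo-4,6-bis(methoxymethoxy)benzaldehyde
Product: 5 [2-(tert-butyldimethylsilyloxy)-3-iodo-4,6-bis(methoxymethoxy)phenyl]methanol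
Conditions: NaBH4, THF/MeOH (4:1), −20 → 0 °C; pH 7 buffer
Reagents that add atoms: none
Why: Borohydride reduction of the aryl aldehyde, run cold and quenched at neutral pH so that the benzylic alkoxide does not take over the neighbouring aryl silyl group (1,4 O-to-O silyl shift).

**Step 5**
Reactants: 5 [2-(tert-butyldimethylsilyloxy)-3-iodo-4,6-bis(methoxymethoxy)phenyl]methanol
Product: 6 [2-(tert-butyldimethylsilyloxy)-3-iodo-4,6-bis(methoxymethoxy)phenyl]methyl acetate
Conditions: Ac2O, Et3N, DMAP (cat.), CH2Cl2, 0 °C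
Reagents that add atoms: acetic anhydride, CC(=O)OC(C)=O
Why: DMAP-catalysed O-acetylation of the primary benzylic alcohol under basic conditions, which the acid-labile, electron-rich benzylic system tolerates and which gives a leaving group stable enough to isolate.

**Step 6**
Reactants: 7 5-methylhex-4-enoic acid; 8 1,1'-carbonyldiimidazole
Product: 9 1-(5-methylhex-4-enoyl)imidazole
Conditions: THF, rt, until CO2 evolution stops; used after concentration
Reagents that add atoms: 1,1'-carbonyldiimidazole (compound 8), O=C(n1ccnc1)n1ccnc1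
Why: Acyl imidazole formation by carbonyldiimidazole activation of the carboxylic acid, driven by loss of CO2.

**Step 7**
Reactants: 6 [2-(tert-butyldimethylsilyloxy)-3-iodo-4,6-bis(methoxymethoxy)phenyl]methyl acetate; 9 1-(5-methylhex-4-enoyl)imidazole
Product: 11 (3R)-8-iodo-5,7-bis(methoxymethoxy)-3-(3-methylbut-2-enyl)chroman-2-one, via ortho-quinone methide 10 (not isolated)
Conditions: (5aS,10bR)-2-mesityl-5a,10b-dihydro-4H,6H-indeno[2,1-b][1,2,4]triazolo[4,3-d][1,4]oxazin-2-ium tetrafluoroborate (15 mol %), CsF (2.5 equiv), 18-crown-6, 4 Å MS, THF, −20 °C → rt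
Reagents that add atoms: none
Why: Fluoride removes the only silyl group of 6 and the phenoxide expels acetate to give methide 10, while the carbene freed from the triazolium salt is acylated by 9 and the acyl azolium is deprotonated to a catalyst-bound (Z)-azolium enolate. The enolate α-carbon adds to the exocyclic CH2 of 10 with re-aromatisation, and the phenoxide then attacks the acyl azolium in a 6-exo-trig acyl substitution that closes the lactone and releases the carbene, a formal (4+2) annulation. The closest known reaction type is the carbene-catalysed annulation of fluoride-generated ortho-quinone methides with azolium enolates from acyl imidazoles, which gives 3-substituted dihydrocoumarins. The C3 centre is set by the catalyst: its indane backbone and N-aryl group block one face of the enolate, and the methide carbon, itself not stereogenic, is taken up on the open face to give 3R. The step needs a single methide and attack at its CH2 only; this is secured by the one fluoride-labile ether next to the acetoxymethyl group and by the two donor MOM ethers, which stabilise the methide against oligomerisation, while the aryl iodide and the trisubstituted alkene are spectators. Because the new centre is α to an aryl ester carbonyl, work-up is kept neutral and 11 is opened at once in step 8.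

**Step 8**
Reactants: 11 (3R)-8-iodo-5,7-bis(methoxymethoxy)-3-(3-methylbut-2-enyl)chroman-2-one
Product: 12 2-[(2R)-2-(2-hydroxypropan-2-yl)-5-methylhex-4-enyl]-6-iodo-3,5-bis(methoxymethoxy)phenol
Conditions: MeMgBr (5 equiv), LaCl3·2LiCl (30 mol %), THF, −40 → 0 °C; aq. NH4Cl
Reagents that add atoms: methylmagnesium bromide, C[Mg]Br
Why: Double Grignard addition to the aryl lactone (ester to tertiary alcohol) frees the phenol and builds C(CH3)2OH, and catalytic LaCl3·2LiCl favours 1,2-addition over enolisation of the lactone and of the transient methyl ketone, so the centre is carried over unchanged and can no longer epimerise once the carbinol is formed.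

**Step 9**
Reactants: 12 2-[(2R)-2-(2-hydroxypropan-2-yl)-5-methylhex-4-enyl]-6-iodo-3,5-bis(methoxymethoxy)phenol
Product: 14 1-{2-hydroxy-3-[(2R)-2-(2-hydroxypropan-2-yl)-5-methylhex-4-enyl]-4,6-bis(methoxymethoxy)phenyl}ethanone, via aryl 1-ethoxyvinyl ether 13 (not isolated)
Conditions: Bu3Sn–C(OEt)=CH2 (1.5 equiv), Pd(PPh3)4 (5 mol %), CuI (10 mol %), CsF (2 equiv), DMF, 45 °C; then 0.5 M aq. HCl, THF, 0 °C
Reagents that add atoms: tributyl(1-ethoxyvinyl)stannane, CCCC[Sn](CCCC)(CCCC)C(=C)OCC; water, O
Why: Stille cross-coupling of the aryl iodide with the 1-ethoxyvinyl stannane (an acetyl anion equivalent, copper- and fluoride-assisted for the hindered, electron-rich iodide) and brief dilute-acid hydrolysis of enol ether 13 give the methyl ketone ortho to the free phenol without touching the MOM ethers, the alkene or the tertiary alcohol.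

**Step 10**
Reactants: 1 2,4,6-trihydroxybenzaldehyde
Product: 15 2,4,6-tris(methoxymethoxy)benzaldehyde
Conditions: NaH (3.6 equiv), MOMCl (3.6 equiv), DMF, 0 °C → rt
Reagents that add atoms: chloromethyl methyl ether, COCCl
Why: Exhaustive Williamson etherification through the sodium phenoxides also caps the two hydrogen-bonded ortho hydroxyls and gives the base-stable ring-B aldehyde.

**Step 11**
Reactants: 14 1-{2-hydroxy-3-[(2R)-2-(2-hydroxypropan-2-yl)-5-methylhex-4-enyl]-4,6-bis(methoxymethoxy)phenyl}ethanone; 15 2,4,6-tris(methoxymethoxy)benzaldehyde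
Product: 16 (2E)-1-{2-hydroxy-3-[(2R)-2-(2-hydroxypropan-2-yl)-5-methylhex-4-enyl]-4,6-bis(methoxymethoxy)phenyl}-3-[2,4,6-tris(methoxymethoxy)phenyl]prop-2-en-1-one
Conditions: KOH (excess), EtOH/H2O, rt; cold dilute citric acid to pH 6
Reagents that add atoms: none
Why: Claisen–Schmidt (crossed aldol) condensation of the methyl ketone enolate with the non-enolisable aldehyde and E1cB dehydration give the (E)-enone, with MOM ethers, tertiary alcohol and alkene inert to hydroxide.

**Step 12**
Reactants: 16 (2E)-1-{2-hydroxy-3-[(2R)-2-(2-hydroxypropan-2-yl)-5-methylhex-4-enyl]-4,6-bis(methoxymethoxy)phenyl}-3-[2,4,6-tris(methoxymethoxy)phenyl]prop-2-en-1-one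
Product: 17 (2S)-8-[(2R)-2-(2-hydroxypropan-2-yl)-5-methylhex-4-enyl]-5,7-bis(methoxymethoxy)-2-[2,4,6-tris(methoxymethoxy)phenyl]chroman-4-one
Conditions: N-[3,5-bis(trifluoromethyl)phenyl]-N'-(6'-methoxycinchonan-9-yl)thiourea (15 mol %; 9-epi-quinidine or 9-epi-quinine series, pseudoenantiomer chosen for the 2S configuration of 17), toluene, rt
Reagents that add atoms: none
Why: Enantioselective intramolecular oxa-Michael addition of a 2'-hydroxychalcone under bifunctional cinchona thiourea catalysis (the quinuclidine activates the phenol, the thiourea binds the enone carbonyl) closes ring C in a 6-endo-trig mode; only the 2'-hydroxyl is free, so only the 8-substituted flavanone can form, and the catalyst, not the remote side-chain centre, sets C2 as S.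

**Step 13**
Reactants: 17 (2S)-8-[(2R)-2-(2-hydroxypropan-2-yl)-5-methylhex-4-enyl]-5,7-bis(methoxymethoxy)-2-[2,4,6-tris(methoxymethoxy)phenyl]chroman-4-one
Product: 18 (2S)-5,7-dihydroxy-8-[(2R)-2-(2-hydroxypropan-2-yl)-5-methylhex-4-enyl]-2-(2,4,6-trihydroxyphenyl)chroman-4-one
Conditions: HCl (1.25 M in MeOH), MeOH, rt; NaHCO3 at 0 °C
Reagents that add atoms: none
Why: Acid-catalysed transacetalisation (MOM ether cleavage) in methanol frees the five phenols, and dilute acid at room temperature is chosen so that the tertiary alcohol, the prenyl alkene and the C2–O1 bond are not ionised.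

**Compound list**

1 | 2,4,6-trihydroxybenzaldehyde | O=Cc1c(O)cc(O)cc1O | starting material
2 | 2-hydroxy-4,6-bis(methoxymethoxy)benzaldehyde | O=Cc1c(O)cc(OCOC)cc1OCOC | intermediate
3 | 2-hydroxy-3-iodo-4,6-bis(methoxymethoxy)benzaldehyde | O=Cc1c(O)c(I)c(OCOC)cc1OCOC | intermediate
4 | 2-(tert-butyldimethylsilyloxy)-3-iodo-4,6-bis(methoxymethoxy)benzaldehyde | O=Cc1c(O[Si](C)(C)C(C)(C)C)c(I)c(OCOC)cc1OCOC | intermediate
5 | [2-(tert-butyldimethylsilyloxy)-3-iodo-4,6-bis(methoxymethoxy)phenyl]methanol | OCc1c(O[Si](C)(C)C(C)(C)C)c(I)c(OCOC)cc1OCOC | intermediate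
6 | [2-(tert-butyldimethylsilyloxy)-3-iodo-4,6-bis(methoxymethoxy)phenyl]methyl acetate | CC(=O)OCc1c(O[Si](C)(C)C(C)(C)C)c(I)c(OCOC)cc1OCOC | intermediate
7 | 5-methylhex-4-enoic acid | CC(C)=CCCC(=O)O | starting material
8 | 1,1'-carbonyldiimidazole | O=C(n1ccnc1)n1ccnc1 | starting material
9 | 1-(5-methylhex-4-enoyl)imidazole | CC(C)=CCCC(=O)n1ccnc1 | intermediate
10 | 2-iodo-3,5-bis(methoxymethoxy)-6-methylidenecyclohexa-2,4-dien-1-one | C=C1C(=O)C(I)=C(OCOC)C=C1OCOC | intermediate
11 | (3R)-8-iodo-5,7-bis(methoxymethoxy)-3-(3-methylbut-2-enyl)chroman-2-one | CC(C)=CC[C@H](Cc1c(OCOC)cc(OCOC)c(I)c1O2)C2=O | intermediate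
12 | 2-[(2R)-2-(2-hydroxypropan-2-yl)-5-methylhex-4-enyl]-6-iodo-3,5-bis(methoxymethoxy)phenol | CC(C)=CC[C@H](Cc1c(OCOC)cc(OCOC)c(I)c1O)C(C)(C)O | intermediate
13 | 2-(1-ethoxyethenyl)-6-[(2R)-2-(2-hydroxypropan-2-yl)-5-methylhex-4-enyl]-3,5-bis(methoxymethoxy)phenol | CC(C)=CC[C@H](Cc1c(OCOC)cc(OCOC)c(C(=C)OCC)c1O)C(C)(C)O | intermediate
14 | 1-{2-hydroxy-3-[(2R)-2-(2-hydroxypropan-2-yl)-5-methylhex-4-enyl]-4,6-bis(methoxymethoxy)phenyl}ethanone | CC(C)=CC[C@H](Cc1c(OCOC)cc(OCOC)c(C(C)=O)c1O)C(C)(C)O | intermediate
15 | 2,4,6-tris(methoxymethoxy)benzaldehyde | O=Cc1c(OCOC)cc(OCOC)cc1OCOC | intermediate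
16 | (2E)-1-{2-hydroxy-3-[(2R)-2-(2-hydroxypropan-2-yl)-5-methylhex-4-enyl]-4,6-bis(methoxymethoxy)phenyl}-3-[2,4,6-tris(methoxymethoxy)phenyl]prop-2-en-1-one | CC(C)=CC[C@H](Cc1c(OCOC)cc(OCOC)c(C(=O)/C=C/c2c(OCOC)cc(OCOC)cc2OCOC)c1O)C(C)(C)O | intermediate
17 | (2S)-8-[(2R)-2-(2-hydroxypropan-2-yl)-5-methylhex-4-enyl]-5,7-bis(methoxymethoxy)-2-[2,4,6-tris(methoxymethoxy)phenyl]chroman-4-one | CC(C)=CC[C@H](Cc1c(OCOC)cc(OCOC)c2c1O[C@H](c1c(OCOC)cc(OCOC)cc1OCOC)CC2=O)C(C)(C)O | intermediate
18 | (2S)-5,7-dihydroxy-8-[(2R)-2-(2-hydroxypropan-2-yl)-5-methylhex-4-enyl]-2-(2,4,6-trihydroxyphenyl)chroman-4-one | CC(C)=CC[C@H](Cc1c(O)cc(O)c2c1O[C@H](c1c(O)cc(O)cc1O)CC2=O)C(C)(C)O | target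

**Totals**

Total step count: 13.
Longest linear sequence: 11 steps (steps 1–5, 7–9, 11–13).

**Steps most likely to fail**

Step 7. What may go wrong: the donor-stabilised, iodine-flanked methide may be intercepted by acetate, imidazole or a second methide faster than by the azolium enolate, or the unbranched aliphatic enolate may add with poor facial selectivity. The fallback replaces the annulation by an auxiliary-controlled enolate alkylation; it sets out from aldehyde 4 and returns at lactone 11. Commercial (4R)-4-benzyl-1,3-oxazolidin-2-one is N-acylated with diethylphosphonoacetic acid (pivaloyl chloride, Et3N, LiCl) to diethyl {2-[(4R)-4-benzyl-2-oxo-1,3-oxazolidin-3-yl]-2-oxoethyl}phosphonate F1. Horner–Wadsworth–Emmons olefination of 4 with it (LiCl, iPr2NEt, MeCN) should give the enoyl imide (4R)-4-benzyl-3-{(2E)-3-[2-(tert-butyldimethylsilyloxy)-3-iodo-4,6-bis(methoxymethoxy)phenyl]prop-2-enoyl}-1,3-oxazolidin-2-one F2. Diimide (2-nitrobenzenesulfonylhydrazide, Et3N, CH2Cl2), which leaves the aryl iodide alone, reduces the conjugated alkene to (4R)-4-benzyl-3-{3-[2-(tert-butyldimethylsilyloxy)-3-iodo-4,6-bis(methoxymethoxy)phenyl]propanoyl}-1,3-oxazolidin-2-one F3. Evans alkylation of its sodium (Z)-enolate (NaN(SiMe3)2, THF, −78 °C) with 1-bromo-3-methylbut-2-ene, on the face opposite the benzyl group, gives (4R)-4-benzyl-3-[(2R)-2-{[2-(tert-butyldimethylsilyloxy)-3-iodo-4,6-bis(methoxymethoxy)phenyl]methyl}-5-methylhex-4-enoyl]-1,3-oxazolidin-2-one F4. Buffered fluoride (Bu4NF, AcOH, THF, 0 °C) then removes the silyl group, and the phenol displaces the oxazolidinone to close lactone 11, from which step 8 follows.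

Step 12. What may go wrong: poor facial selectivity in the conjugate addition to the hindered, electron-rich enone, and erosion of C2 by reversible ring opening under the basic catalyst. The fallback replaces catalyst control by separation with recycling; it sets out from chalcone 16 and returns at flavanone 17. Unselective closure (NaOAc, EtOH, 60 °C) would give 17 together with its C2 epimer (2R)-8-[(2R)-2-(2-hydroxypropan-2-yl)-5-methylhex-4-enyl]-5,7-bis(methoxymethoxy)-2-[2,4,6-tris(methoxymethoxy)phenyl]chroman-4-one F5. Because the side-chain centre is fixed, the two are diastereomers and would be separated by preparative HPLC; the unwanted epimer is returned to the same equilibrating conditions (ring opening to 16 and re-closure) until the material is drawn into 17.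

Step 13. What may go wrong: acid-induced loss of the C2 configuration (ring opening to the chalcone, or ionisation of the C2–O1 bond helped by the trioxygenated ring B), or ionisation of the tertiary alcohol with ether formation onto the C7 phenol or the prenyl group. The fallback replaces protic solvolysis by an aprotic acetal-to-silyl-ether exchange; it sets out from 17 and returns at target 18. TMSOTf with 2,2'-bipyridyl (CH3CN, 0 °C) converts the five aryl MOM ethers, and the tertiary alcohol, into trimethylsilyl ethers, giving (2S)-8-{(2R)-5-methyl-2-[2-(trimethylsilyloxy)propan-2-yl]hex-4-enyl}-5,7-bis(trimethylsilyloxy)-2-[2,4,6-tris(trimethylsilyloxy)phenyl]chroman-4-one F6. This is not isolated but hydrolysed near neutral pH (water, then dilute citric acid in MeOH) to 18.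

**Further compounds**

F1 | step 7 | diethyl {2-[(4R)-4-benzyl-2-oxo-1,3-oxazolidin-3-yl]-2-oxoethyl}phosphonate | CCOP(=O)(OCC)CC(=O)N1[C@H](Cc2ccccc2)COC1=O
F2 | step 7 | (4R)-4-benzyl-3-{(2E)-3-[2-(tert-butyldimethylsilyloxy)-3-iodo-4,6-bis(methoxymethoxy)phenyl]prop-2-enoyl}-1,3-oxazolidin-2-one | O=C(/C=C/c1c(O[Si](C)(C)C(C)(C)C)c(I)c(OCOC)cc1OCOC)N1[C@H](Cc2ccccc2)COC1=O
F3 | step 7 | (4R)-4-benzyl-3-{3-[2-(tert-butyldimethylsilyloxy)-3-iodo-4,6-bis(methoxymethoxy)phenyl]propanoyl}-1,3-oxazolidin-2-one | O=C(CCc1c(O[Si](C)(C)C(C)(C)C)c(I)c(OCOC)cc1OCOC)N1[C@H](Cc2ccccc2)COC1=O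
F4 | step 7 | (4R)-4-benzyl-3-[(2R)-2-{[2-(tert-butyldimethylsilyloxy)-3-iodo-4,6-bis(methoxymethoxy)phenyl]methyl}-5-methylhex-4-enoyl]-1,3-oxazolidin-2-one | CC(C)=CC[C@H](Cc1c(O[Si](C)(C)C(C)(C)C)c(I)c(OCOC)cc1OCOC)C(=O)N1[C@H](Cc2ccccc2)COC1=O
F5 | step 12 | (2R)-8-[(2R)-2-(2-hydroxypropan-2-yl)-5-methylhex-4-enyl]-5,7-bis(methoxymethoxy)-2-[2,4,6-tris(methoxymethoxy)phenyl]chroman-4-one | CC(C)=CC[C@H](Cc1c(OCOC)cc(OCOC)c2c1O[C@@H](c1c(OCOC)cc(OCOC)cc1OCOC)CC2=O)C(C)(C)O
F6 | step 13 | (2S)-8-{(2R)-5-methyl-2-[2-(trimethylsilyloxy)propan-2-yl]hex-4-enyl}-5,7-bis(trimethylsilyloxy)-2-[2,4,6-tris(trimethylsilyloxy)phenyl]chroman-4-one | CC(C)=CC[C@H](Cc1c(O[Si](C)(C)C)cc(O[Si](C)(C)C)c2c1O[C@H](c1c(O[Si](C)(C)C)cc(O[Si](C)(C)C)cc1O[Si](C)(C)C)CC2=O)C(C)(C)O[Si](C)(C)C
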